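**Retrosynthetic overview**

- The target is released from its fully protected form by one fluoride treatment, which removes two aryl silyl ethers and a 2-(trimethylsilyl)ethyl ester; before that the C1 hydroxyl of a salicylate is methylated.
- The strategy rests on ring A, the hexasubstituted benzene: its run C1(OCH3)–C2(prenyl)–C3(OH)–C4(prenyl) is an enolized 2,4-diprenylated acetoacetate, and C5(arylethyl)–C6(CO2H) is a β-substituted propiolate. Ring A is the only ring formed, by a [4+2] cycloaddition of a 1-methoxy-1,3-bis(silyloxy)diene with an alk-2-ynoate (bonds C4–C5 and C1–C6), followed by loss of methanol.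
- The diene comes from methyl acetoacetate by γ- then α-prenylation and two successive O-silylations (tert-butyldimethylsilyl at the C3 oxygen, trimethylsilyl at the C1 oxygen).
- The ynoate comes from 4-(4-hydroxyphenyl)butan-2-one, whose phenol ring (ring B) is bought: silylation, methyl ketone to terminal alkyne, carboxylation, esterification.

Key step: step 9

Remark: the target has no stereocentre. Ring A is numbered C1 (OCH3), C2 (prenyl), C3 (OH), C4 (prenyl), C5 (arylethyl), C6 (CO2H), and the diene and ynoate carbons carry the numbers of the ring atoms they become. The remote phenol is carried as a triisopropylsilyl ether so that it withstands the carbonate-mediated methylation.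

**Route**

Step 1
Reactants: 1 methyl acetoacetate; 2 prenyl bromide (1-bromo-3-methylbut-2-ene)
Product: 3 methyl 7-methyl-3-oxooct-6-enoate
Conditions: NaH, THF, 0 °C; n-BuLi, 0 °C; 2 (1.0 equiv), 0 °C to rt; 1 M HCl
Reagents that add atoms: none
Why: γ-Alkylation of the acetoacetate dianion, in which the more basic terminal carbanion reacts first with the allylic bromide by SN2 substitution and leaves the stabilized enolate untouched.

Step 2
Reactants: 3 methyl 7-methyl-3-oxooct-6-enoate; 2 prenyl bromide
Product: 4 methyl 7-methyl-2-(3-methylbut-2-en-1-yl)-3-oxooct-6-enoate (racemic)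
Conditions: 2 (1.05 equiv), K2CO3, acetone, reflux
Reagents that add atoms: none
Why: C-Alkylation of the β-keto ester enolate at the doubly activated α-carbon (SN2 with an allylic bromide), where mild carbonate base and one equivalent of bromide limit dialkylation and the new stereocentre is formed racemic and erased in step 3.

Step 3
Reactants: 4 methyl 7-methyl-2-(3-methylbut-2-en-1-yl)-3-oxooct-6-enoate
Product: 5 methyl 3-(tert-butyldimethylsilyloxy)-7-methyl-2-(3-methylbut-2-en-1-yl)octa-2,6-dienoate (mixture of C2=C3 isomers)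
Conditions: TBSOTf, Et3N, CH2Cl2, 0 °C to rt
Reagents that add atoms: tert-butyldimethylsilyl trifluoromethanesulfonate (TBSOTf), CC(C)(C)[Si](C)(C)OS(=O)(=O)C(F)(F)F
Why: Soft enolization and O-silylation of the β-keto ester (silyl enol ether formation), in which the amine removes the acidic α-hydrogen while the silyl triflate traps the ketone oxygen; the C2=C3 geometry is of no consequence because this bond becomes the central single bond of the diene.

Step 4
Reactants: 5 methyl 3-(tert-butyldimethylsilyloxy)-7-methyl-2-(3-methylbut-2-en-1-yl)octa-2,6-dienoate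
Product: 6 (3Z)-3-(tert-butyldimethylsilyloxy)-1-methoxy-7-methyl-2-(3-methylbut-2-en-1-yl)-1-(trimethylsilyloxy)octa-1,3,6-triene (C1=C2 geometry not controlled)
Conditions: LiN(iPr)2, THF, −78 °C; TMSCl, −78 °C to rt; hexane, filtration under argon, used crude
Reagents that add atoms: chlorotrimethylsilane (TMSCl), C[Si](C)(C)Cl
Why: Vinylogous (γ) deprotonation of the silyloxy enoate at C4 by the amide base and O-silylation of the ester dienolate (silyl ketene acetal formation), in which kinetic deprotonation should place the C4 alkyl group cis to the silyloxy group (3Z) and any deconjugated enol ether isomer of 5 converges on the same diene by α-deprotonation.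

Step 5
Reactants: 7 4-(4-hydroxyphenyl)butan-2-one
Product: 8 4-[4-(triisopropylsilyloxy)phenyl]butan-2-one
Conditions: TIPSCl, imidazole, DMF, rt
Reagents that add atoms: chlorotriisopropylsilane (TIPSCl), CC(C)[Si](Cl)(C(C)C)C(C)C
Why: Imidazole-promoted O-silylation of the phenol, which masks the acidic hydroxyl before the strong-base steps and gives an ether robust to amide bases, alkyllithium and carbonate.

Step 6
Reactants: 8 4-[4-(triisopropylsilyloxy)phenyl]butan-2-one
Product: 10 [4-(but-3-yn-1-yl)phenoxy]triisopropylsilane, via enol phosphate 9 (not isolated)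
Conditions: LiN(iPr)2 (1.05 equiv), THF, −78 °C; ClP(O)(OEt)2, −78 °C to rt; LiN(iPr)2 (2.3 equiv), −78 °C to rt; aq. NH4Cl
Reagents that add atoms: none
Why: Enol phosphate elimination of a methyl ketone, in which the kinetic enolate forms at the methyl group, O-phosphorylation gives the 1-en-2-yl phosphate 9, and excess amide base eliminates diethyl phosphate to the terminal alkyne, held as its acetylide until the quench.

Step 7
Reactants: 10 [4-(but-3-yn-1-yl)phenoxy]triisopropylsilane
Product: 11 5-[4-(triisopropylsilyloxy)phenyl]pent-2-ynoic acid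
Conditions: n-BuLi, THF, −78 °C; CO2, −78 to 0 °C; 1 M HCl, 0 °C
Reagents that add atoms: carbon dioxide, O=C=O
Why: Carboxylation of the lithium acetylide, the terminal C–H being the only site deprotonated by n-BuLi at low temperature and the aryl silyl ether tolerating both the base and the cold dilute acid.

Step 8
Reactants: 11 5-[4-(triisopropylsilyloxy)phenyl]pent-2-ynoic acid; 12 2-(trimethylsilyl)ethanol
Product: 13 2-(trimethylsilyl)ethyl 5-[4-(triisopropylsilyloxy)phenyl]pent-2-ynoate
Conditions: 12, DCC, DMAP (cat.), CH2Cl2, 0 °C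
Reagents that add atoms: none
Why: Steglich esterification, in which the O-acylisourea from DCC is intercepted by DMAP and then by the primary alcohol, the low temperature limiting conjugate addition to the ynoate.

Step 9
Reactants: 6 (3Z)-3-(tert-butyldimethylsilyloxy)-1-methoxy-7-methyl-2-(3-methylbut-2-en-1-yl)-1-(trimethylsilyloxy)octa-1,3,6-triene; 13 2-(trimethylsilyl)ethyl 5-[4-(triisopropylsilyloxy)phenyl]pent-2-ynoate
Product: 16 2-(trimethylsilyl)ethyl 4-(tert-butyldimethylsilyloxy)-2-hydroxy-3,5-bis(3-methylbut-2-en-1-yl)-6-{2-[4-(triisopropylsilyloxy)phenyl]ethyl}benzoate, via cyclohexa-1,4-diene cycloadduct 14 (not isolated), via aryl trimethylsilyl ether 15 (not isolated)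
Conditions: 6 (2.5 equiv), toluene (minimal), sealed tube, argon, 150 °C; then 1 M HCl, THF, 0 °C
Reagents that add atoms: none
Why: The electron-rich diene 6, whose HOMO coefficient is largest at C4, should add across the electron-poor triple bond of 13 in a thermal, concerted but asynchronous normal-demand Diels-Alder reaction, bond C4–C5 (diene terminus to the β-carbon) leading and bond C1–C6 (ketene acetal carbon to the α-carbon) following. The closest known reaction type is the cycloaddition of 1-alkoxy-1,3-bis(silyloxy)buta-1,3-dienes with alk-2-ynoates, which gives 2,4-dioxygenated benzoates after loss of the alcohol. Ring A is closed by this intermolecular [4+2] cycloaddition, both ring bonds being made in the one event, and 14 then aromatizes by 1,4-elimination of methanol from the C1 ketal carbon and the C4 hydrogen. The two sp3 centres of 14 (C1 and C4) form without control and are erased on aromatization, so the step sets no stereocentre. The selectivity needed is regiochemical and is secured by pairing the nucleophilic C4 terminus with the electrophilic β-carbon of the ynoate, which puts the arylethyl carbon next to the C4 prenyl and the ester next to the C1 oxygen, while the (3Z) geometry keeps the C4 substituent on the outside of the s-cis diene and the C2 substituent favours that conformer. The labile aryl trimethylsilyl ether 15 is hydrolysed in the acidic work-up whereas the bulkier silyl ether at C3 stays, so the two ring oxygens leave the step differentiated.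

Step 10
Reactants: 16 2-(trimethylsilyl)ethyl 4-(tert-butyldimethylsilyloxy)-2-hydroxy-3,5-bis(3-methylbut-2-en-1-yl)-6-{2-[4-(triisopropylsilyloxy)phenyl]ethyl}benzoate
Product: 17 2-(trimethylsilyl)ethyl 4-(tert-butyldimethylsilyloxy)-2-methoxy-3,5-bis(3-methylbut-2-en-1-yl)-6-{2-[4-(triisopropylsilyloxy)phenyl]ethyl}benzoate
Conditions: MeI, K2CO3, acetone (dry), 50 °C
Reagents that add atoms: iodomethane, CI
Why: Williamson ether synthesis, in which the only free hydroxyl, the chelated C1 phenol, is deprotonated by carbonate and methylated by SN2 attack on MeI, while the hindered C3 silyl ether, the triisopropylsilyl ether and the ester are inert to anhydrous carbonate in acetone.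

Step 11
Reactants: 17 2-(trimethylsilyl)ethyl 4-(tert-butyldimethylsilyloxy)-2-methoxy-3,5-bis(3-methylbut-2-en-1-yl)-6-{2-[4-(triisopropylsilyloxy)phenyl]ethyl}benzoate
Product: 18 4-hydroxy-6-[2-(4-hydroxyphenyl)ethyl]-2-methoxy-3,5-bis(3-methylbut-2-en-1-yl)benzoic acid (CNP0254933.0)
Conditions: Bu4NF (excess), THF, 0 °C to rt; 1 M HCl to pH 3, 0 °C
Reagents that add atoms: none
Why: Fluoride-mediated global desilylation, in which fluoride attacks silicon in all three groups so that the two aryl silyl ethers give phenoxides and the 2-(trimethylsilyl)ethyl ester fragments by β-elimination to ethylene and the carboxylate, avoiding attack at the doubly ortho-substituted ester carbonyl.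

**Compound list**

1 | methyl acetoacetate | COC(=O)CC(C)=O | starting material
2 | prenyl bromide (1-bromo-3-methylbut-2-ene) | CC(C)=CCBr | starting material
3 | methyl 7-methyl-3-oxooct-6-enoate | COC(=O)CC(=O)CCC=C(C)C | intermediate
4 | methyl 7-methyl-2-(3-methylbut-2-en-1-yl)-3-oxooct-6-enoate (racemic) | COC(=O)C(CC=C(C)C)C(=O)CCC=C(C)C | intermediate
5 | methyl 3-(tert-butyldimethylsilyloxy)-7-methyl-2-(3-methylbut-2-en-1-yl)octa-2,6-dienoate (C2=C3 isomer mixture) | COC(=O)C(CC=C(C)C)=C(O[Si](C)(C)C(C)(C)C)CCC=C(C)C | intermediate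
6 | (3Z)-3-(tert-butyldimethylsilyloxy)-1-methoxy-7-methyl-2-(3-methylbut-2-en-1-yl)-1-(trimethylsilyloxy)octa-1,3,6-triene (C1=C2 geometry undefined) | COC(O[Si](C)(C)C)=C(CC=C(C)C)/C(O[Si](C)(C)C(C)(C)C)=C/CC=C(C)C | intermediate
7 | 4-(4-hydroxyphenyl)butan-2-one | CC(=O)CCc1ccc(O)cc1 | starting material
8 | 4-[4-(triisopropylsilyloxy)phenyl]butan-2-one | CC(=O)CCc1ccc(O[Si](C(C)C)(C(C)C)C(C)C)cc1 | intermediate
9 | diethyl 4-[4-(triisopropylsilyloxy)phenyl]but-1-en-2-yl phosphate | C=C(OP(=O)(OCC)OCC)CCc1ccc(O[Si](C(C)C)(C(C)C)C(C)C)cc1 | intermediate (not isolated)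
10 | [4-(but-3-yn-1-yl)phenoxy]triisopropylsilane | C#CCCc1ccc(O[Si](C(C)C)(C(C)C)C(C)C)cc1 | intermediate
11 | 5-[4-(triisopropylsilyloxy)phenyl]pent-2-ynoic acid | OC(=O)C#CCCc1ccc(O[Si](C(C)C)(C(C)C)C(C)C)cc1 | intermediate
12 | 2-(trimethylsilyl)ethanol | C[Si](C)(C)CCO | starting material
13 | 2-(trimethylsilyl)ethyl 5-[4-(triisopropylsilyloxy)phenyl]pent-2-ynoate | C[Si](C)(C)CCOC(=O)C#CCCc1ccc(O[Si](C(C)C)(C(C)C)C(C)C)cc1 | intermediate
14 | 2-(trimethylsilyl)ethyl 4-(tert-butyldimethylsilyloxy)-6-methoxy-3,5-bis(3-methylbut-2-en-1-yl)-2-{2-[4-(triisopropylsilyloxy)phenyl]ethyl}-6-(trimethylsilyloxy)cyclohexa-1,4-diene-1-carboxylate (diastereomer mixture) | COC1(O[Si](C)(C)C)C(CC=C(C)C)=C(O[Si](C)(C)C(C)(C)C)C(CC=C(C)C)C(CCc2ccc(O[Si](C(C)C)(C(C)C)C(C)C)cc2)=C1C(=O)OCC[Si](C)(C)C | intermediate (not isolated)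
15 | 2-(trimethylsilyl)ethyl 4-(tert-butyldimethylsilyloxy)-3,5-bis(3-methylbut-2-en-1-yl)-6-{2-[4-(triisopropylsilyloxy)phenyl]ethyl}-2-(trimethylsilyloxy)benzoate | C[Si](C)(C)CCOC(=O)c1c(O[Si](C)(C)C)c(CC=C(C)C)c(O[Si](C)(C)C(C)(C)C)c(CC=C(C)C)c1CCc1ccc(O[Si](C(C)C)(C(C)C)C(C)C)cc1 | intermediate (not isolated)
16 | 2-(trimethylsilyl)ethyl 4-(tert-butyldimethylsilyloxy)-2-hydroxy-3,5-bis(3-methylbut-2-en-1-yl)-6-{2-[4-(triisopropylsilyloxy)phenyl]ethyl}benzoate | C[Si](C)(C)CCOC(=O)c1c(O)c(CC=C(C)C)c(O[Si](C)(C)C(C)(C)C)c(CC=C(C)C)c1CCc1ccc(O[Si](C(C)C)(C(C)C)C(C)C)cc1 | intermediate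
17 | 2-(trimethylsilyl)ethyl 4-(tert-butyldimethylsilyloxy)-2-methoxy-3,5-bis(3-methylbut-2-en-1-yl)-6-{2-[4-(triisopropylsilyloxy)phenyl]ethyl}benzoate | C[Si](C)(C)CCOC(=O)c1c(OC)c(CC=C(C)C)c(O[Si](C)(C)C(C)(C)C)c(CC=C(C)C)c1CCc1ccc(O[Si](C(C)C)(C(C)C)C(C)C)cc1 | intermediate
18 | 4-hydroxy-6-[2-(4-hydroxyphenyl)ethyl]-2-methoxy-3,5-bis(3-methylbut-2-en-1-yl)benzoic acid | COc1c(CC=C(C)C)c(O)c(CC=C(C)C)c(CCc2ccc(O)cc2)c1C(=O)O | target

**Step count and risks**

Total step count: 11. Longest linear sequence: 7 steps (steps 5–8 followed by steps 9–11; the diene arm, steps 1–4 followed by steps 9–11, is equally long).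

Steps most likely to fail:

1. Step 9. The cycloaddition may stall because a tetrasubstituted diene has to meet a β-branched ynoate, while at the temperature needed the diene is slowly lost by silyl transfer and hydrolysis. The fallback raises the reactivity of the dienophile by carrying the future carboxyl carbon at the aldehyde oxidation level and adjusting it afterwards; it sets out from alkyne 10 (with diene 6) and comes back to the route at target 18. Alkyne 10 is lithiated (n-BuLi, THF, −78 °C) and formylated with DMF, with inverse quench into aq. KH2PO4, to give 5-[4-(triisopropylsilyloxy)phenyl]pent-2-ynal F1. This far more electrophilic alkyne should undergo the same [4+2] addition with 6 at or slightly above room temperature with the same regiochemistry. After loss of methanol and the acidic work-up this should give 4-(tert-butyldimethylsilyloxy)-2-hydroxy-3,5-bis(3-methylbut-2-en-1-yl)-6-{2-[4-(triisopropylsilyloxy)phenyl]ethyl}benzaldehyde F2. O-Methylation (MeI, K2CO3, acetone) should give 4-(tert-butyldimethylsilyloxy)-2-methoxy-3,5-bis(3-methylbut-2-en-1-yl)-6-{2-[4-(triisopropylsilyloxy)phenyl]ethyl}benzaldehyde F3. Pinnick oxidation (NaClO2, NaH2PO4, excess 2-methylbut-2-ene, t-BuOH/H2O) should give 4-(tert-butyldimethylsilyloxy)-2-methoxy-3,5-bis(3-methylbut-2-en-1-yl)-6-{2-[4-(triisopropylsilyloxy)phenyl]ethyl}benzoic acid F4, and Bu4NF in THF then removes the two silyl ethers to give 18.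

2. Step 4. Enolization of 5 toward C4 may be incomplete or may place the C4 alkyl group on the inside of the diene, and the silyl ketene acetal is easily lost by hydrolysis during isolation. The fallback leaves the C4 prenyl group off the diene, so that the enolized terminus is a methyl group without geometry, and adds it to the arene afterwards by a para-Claisen rearrangement; it sets out from 1 and 2 and comes back at 16. C-Prenylation of 1 (2, K2CO3, acetone) gives methyl 2-(3-methylbut-2-en-1-yl)-3-oxobutanoate F5, and silylation (TBSOTf, Et3N) gives methyl 3-(tert-butyldimethylsilyloxy)-2-(3-methylbut-2-en-1-yl)but-2-enoate F6. Treatment with LiN(iPr)2 and TMSCl gives 3-(tert-butyldimethylsilyloxy)-1-methoxy-2-(3-methylbut-2-en-1-yl)-1-(trimethylsilyloxy)buta-1,3-diene F7. Cycloaddition of this diene with 13 under the conditions of step 9 should give 2-(trimethylsilyl)ethyl 4-(tert-butyldimethylsilyloxy)-2-hydroxy-3-(3-methylbut-2-en-1-yl)-6-{2-[4-(triisopropylsilyloxy)phenyl]ethyl}benzoate F8, in which ring carbon C4 carries hydrogen. O-Prenylation of the C1 hydroxyl (2, K2CO3, acetone) gives 2-(trimethylsilyl)ethyl 4-(tert-butyldimethylsilyloxy)-3-(3-methylbut-2-en-1-yl)-2-(3-methylbut-2-en-1-yloxy)-6-{2-[4-(triisopropylsilyloxy)phenyl]ethyl}benzoate F9. Heating in N,N-diethylaniline at about 190 °C should move the prenyl group to C4, the only open ring position, by two consecutive [3,3] shifts (Claisen then Cope, both ortho positions being blocked), which regenerates the C1 hydroxyl and gives 16.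

3. Step 10. Alkylation of the chelated, doubly flanked hydroxyl may be slow enough that carbonate cleaves a silyl ether, after which the freed oxygen is methylated as well. The fallback is a Mitsunobu etherification of 16 with methanol (PPh3, diisopropyl azodicarboxylate, THF, 0 °C to rt), which activates the alcohol under neutral conditions instead of forming the phenoxide; it sets out from 16 and comes back at 17. No compound outside the compound list is formed, which the block records as none F0.

**Further compounds**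

F1 | step 9 | 5-[4-(triisopropylsilyloxy)phenyl]pent-2-ynal | O=CC#CCCc1ccc(O[Si](C(C)C)(C(C)C)C(C)C)cc1
F2 | step 9 | 4-(tert-butyldimethylsilyloxy)-2-hydroxy-3,5-bis(3-methylbut-2-en-1-yl)-6-{2-[4-(triisopropylsilyloxy)phenyl]ethyl}benzaldehyde | O=Cc1c(O)c(CC=C(C)C)c(O[Si](C)(C)C(C)(C)C)c(CC=C(C)C)c1CCc1ccc(O[Si](C(C)C)(C(C)C)C(C)C)cc1
F3 | step 9 | 4-(tert-butyldimethylsilyloxy)-2-methoxy-3,5-bis(3-methylbut-2-en-1-yl)-6-{2-[4-(triisopropylsilyloxy)phenyl]ethyl}benzaldehyde | O=Cc1c(OC)c(CC=C(C)C)c(O[Si](C)(C)C(C)(C)C)c(CC=C(C)C)c1CCc1ccc(O[Si](C(C)C)(C(C)C)C(C)C)cc1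
F4 | step 9 | 4-(tert-butyldimethylsilyloxy)-2-methoxy-3,5-bis(3-methylbut-2-en-1-yl)-6-{2-[4-(triisopropylsilyloxy)phenyl]ethyl}benzoic acid | OC(=O)c1c(OC)c(CC=C(C)C)c(O[Si](C)(C)C(C)(C)C)c(CC=C(C)C)c1CCc1ccc(O[Si](C(C)C)(C(C)C)C(C)C)cc1
F5 | step 4 | methyl 2-(3-methylbut-2-en-1-yl)-3-oxobutanoate | COC(=O)C(CC=C(C)C)C(C)=O
F6 | step 4 | methyl 3-(tert-butyldimethylsilyloxy)-2-(3-methylbut-2-en-1-yl)but-2-enoate | COC(=O)C(CC=C(C)C)=C(C)O[Si](C)(C)C(C)(C)C
F7 | step 4 | 3-(tert-butyldimethylsilyloxy)-1-methoxy-2-(3-methylbut-2-en-1-yl)-1-(trimethylsilyloxy)buta-1,3-diene | COC(O[Si](C)(C)C)=C(CC=C(C)C)C(=C)O[Si](C)(C)C(C)(C)C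
F8 | step 4 | 2-(trimethylsilyl)ethyl 4-(tert-butyldimethylsilyloxy)-2-hydroxy-3-(3-methylbut-2-en-1-yl)-6-{2-[4-(triisopropylsilyloxy)phenyl]ethyl}benzoate | C[Si](C)(C)CCOC(=O)c1c(O)c(CC=C(C)C)c(O[Si](C)(C)C(C)(C)C)cc1CCc1ccc(O[Si](C(C)C)(C(C)C)C(C)C)cc1
F9 | step 4 | 2-(trimethylsilyl)ethyl 4-(tert-butyldimethylsilyloxy)-3-(3-methylbut-2-en-1-yl)-2-(3-methylbut-2-en-1-yloxy)-6-{2-[4-(triisopropylsilyloxy)phenyl]ethyl}benzoate | C[Si](C)(C)CCOC(=O)c1c(OCC=C(C)C)c(CC=C(C)C)c(O[Si](C)(C)C(C)(C)C)cc1CCc1ccc(O[Si](C(C)C)(C(C)C)C(C)C)cc1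
F0 | step 10 | none | none
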